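Numbering: ring C1 (CH–O-acyl), C2 (C=O), C3 (C–CH3, oxirane), C4 (oxirane CH), C5 (CH2), C6 (CH); chain C7 (oxirane C), C14 (its CH2), C8 (C=O), C9=C10, C11 (CMe2OH).
Enabling feature: on the carbocycle the C3 methyl and the C6 branch are para and C2–C4 carry only oxygen that a ring alkene can supply, so the ring is the para Diels–Alder adduct of isoprene and an acrylate whose carboxyl carbon is C7.
Cuts: C4–C5 and C1–C6 ([4+2]); then C8–C9 (alkenyl–aldehyde coupling), C7–C8 (Stille CH2OH), C7–C14 (MeMgBr on the carboxyl), C1–O and the ester C–O bond.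
Forward order: carbocycle first; C14 and an enol triflate are set on C7; the ring alkene is transposed to the C2 enone and converted into the cis-epoxy ketone; C1 is oxygenated and acylated; the C7 oxirane and the C8–C13 chain come last.
Stereochemistry: C6 from the chiral oxazaborolidinium catalyst; a transient C2 carbinol (Luche, cis to the C6 branch) directs the C3/C4 epoxide; C1 by enolate oxidation anti to the C6 branch; C7 by Sharpless epoxidation with L-(+)-tartrate; C9=C10 (E) by syn-hydrostannation.

Key step: step 1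

Assumption: with acrylates the oxazaborolidinium ion derived from (S)-α,α-diphenylprolinol is taken to give the (1R) adduct (α-C–H···O binding mode); if the sense were the reverse, the mirror-image catalyst, equally available, would be used.

Step 1
Reactants: 1 isoprene; 2 2,2,2-trifluoroethyl acrylate
Product: 3 2,2,2-trifluoroethyl (1R)-4-methylcyclohex-3-ene-1-carboxylate
Conditions: (S)-o-tolyl-oxazaborolidine·Tf2NH (10–20 mol%), CH2Cl2, 0 °C
Reagents that add atoms: none
Why: The N-protonated oxazaborolidine binds the s-trans acrylate at boron and lowers its LUMO, so that isoprene adds in a concerted, asynchronous, suprafacial [4+2] cycloaddition in which the C4–C5 bond (diene terminus next to the methyl-bearing carbon, acrylate β-carbon) forms ahead of C1–C6. The closest known reaction type is the cationic-oxazaborolidine-catalysed Diels–Alder reaction of trifluoroethyl acrylate with simple 1,3-dienes. The carbocycle closes in the thermally allowed [π4s+π2s] mode, leaving the C2=C3 alkene. C6, the only new stereocentre, is set by the catalyst, whose aryl group shields one face of the bound acrylate. The step needs para regioselectivity, secured by the larger HOMO coefficient at diene terminus C4 and enhanced by the Lewis acid, and enantioface selection, secured by the chiral boron cation.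

Step 2
Reactants: 3 2,2,2-trifluoroethyl (1R)-4-methylcyclohex-3-ene-1-carboxylate
Product: 5 1-[(1R)-4-methylcyclohex-3-en-1-yl]ethan-1-one, via Weinreb amide 4 (not isolated)
Conditions: MeNH(OMe)·HCl, i-PrMgCl, THF, −20 °C; then MeMgBr, 0 °C; aq. NH4Cl
Reagents that add atoms: methylmagnesium bromide, C[Mg]Br
Why: Magnesium-amide aminolysis of the activated ester gives the Weinreb amide, whose chelated tetrahedral adduct with MeMgBr stops at the methyl ketone (Weinreb ketone synthesis) and brings in C14 without equilibrating C6.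

Step 3
Reactants: 5 1-[(1R)-4-methylcyclohex-3-en-1-yl]ethan-1-one
Product: 7 1-[(1R)-4-methylcyclohex-3-en-1-yl]ethenyl trifluoromethanesulfonate, via potassium enolate 6 (not isolated)
Conditions: KHMDS, THF, −78 °C; then PhNTf2, −78 to 0 °C; aq. NH4Cl
Reagents that add atoms: N-phenylbis(trifluoromethanesulfonimide), O=S(=O)(N(c1ccccc1)S(=O)(=O)C(F)(F)F)C(F)(F)F
Why: Kinetic deprotonation at the methyl group and O-sulfonylation of the less substituted enolate (enol triflate formation) gives the terminal C7=C14 triflate without enolising toward C6.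

Step 4
Reactants: 7 1-[(1R)-4-methylcyclohex-3-en-1-yl]ethenyl trifluoromethanesulfonate
Product: 9 conjugated oxime (C2=N–OH and C3=C4), via nitrosochloride 8 (not isolated)
Conditions: isoamyl nitrite, conc. HCl, i-PrOH, −15 °C; then pyridine, DMF, 60 °C
Reagents that add atoms: isoamyl nitrite, CC(C)CCON=O
Why: Markovnikov nitrosochlorination of the electron-rich trisubstituted ring alkene (NO at C2, Cl at C3; the enol triflate alkene is too electron-poor to react) followed by base-induced dehydrochlorination toward C4 gives the conjugated oxime, the sequence that converts limonene into carvoxime.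

Step 5
Reactants: 9 conjugated oxime
Product: 10 1-[(1R)-4-methyl-3-oxocyclohex-4-en-1-yl]ethenyl trifluoromethanesulfonate
Conditions: 5% aq. oxalic acid, THF, 60 °C
Reagents that add atoms: water, O
Why: Acid-catalysed oxime hydrolysis (deoximation) releases the 2-methyl enone, and the enol triflate is stable to dilute aqueous acid.

Step 6
Reactants: 10 enone triflate
Product: 11 cis allylic alcohol (C2–OH on the face of the C6 branch)
Conditions: NaBH4, CeCl3·7H2O, MeOH, −78 °C
Reagents that add atoms: none
Why: Luche 1,2-reduction, in which axial hydride attack on the half-chair with the C6 branch equatorial gives the equatorial C2 carbinol cis to that branch, as carvone gives cis-carveol.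

Step 7
Reactants: 11 cis allylic alcohol
Product: 12 all-cis epoxy alcohol (C2–OH; C3/C4 oxirane; C6 branch on one face)
Conditions: VO(acac)2 (cat.), t-BuOOH, CH2Cl2, 0 °C to rt
Reagents that add atoms: tert-butyl hydroperoxide, CC(C)(C)OO
Why: Vanadium-catalysed hydroxyl-directed epoxidation delivers oxygen to C3=C4 from the face of the C2 hydroxyl, which sets C3 and C4, and leaves the undirected, electron-poor enol triflate alkene untouched.

Step 8
Reactants: 12 all-cis epoxy alcohol
Product: 13 cis-epoxy ketone triflate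
Conditions: Dess–Martin periodinane, NaHCO3, CH2Cl2, 0 °C to rt
Reagents that add atoms: none
Why: Dess–Martin oxidation of the secondary carbinol restores the C2 ketone under neutral conditions that spare the oxirane and the triflate.

Step 9
Reactants: 13 cis-epoxy ketone triflate
Product: 15 α-ketol triflate (C1–OH trans to the C6 branch), via sodium enolate 14 (not isolated)
Conditions: NaHMDS, THF, −78 °C; then 2-(phenylsulfonyl)-3-phenyloxaziridine, −78 °C; aq. NH4Cl
Reagents that add atoms: 2-(phenylsulfonyl)-3-phenyloxaziridine, O=S(=O)(N1OC1c1ccccc1)c1ccccc1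
Why: Davis oxidation of the only possible enolate (toward C1, since C3 is quaternary), with the oxaziridine approaching anti to the adjacent C6 branch and the oxirane oxygen, gives the trans C1 carbinol, which is also the more stable diequatorial epimer.

Step 10
Reactants: 15 α-ketol triflate; 16 isovaleryl chloride
Product: 17 C1 isovalerate triflate
Conditions: pyridine, DMAP (cat.), CH2Cl2, 0 °C
Reagents that add atoms: none
Why: DMAP-catalysed O-acylation of the single hydroxyl group by the acid chloride.

Step 11
Reactants: 17 C1 isovalerate triflate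
Product: 18 2-substituted allylic alcohol (C7(=C14H2)–C8H2OH)
Conditions: Bu3SnCH2OH, Pd(PPh3)4 (cat.), LiCl, dioxane, 90 °C
Reagents that add atoms: (tributylstannyl)methanol, OC[Sn](CCCC)(CCCC)CCCC
Why: Stille coupling of the enol triflate with the hydroxymethylstannane transfers C8 under neutral conditions compatible with the ketone, the ester and the oxirane.

Step 12
Reactants: 18 2-substituted allylic alcohol
Product: 19 epoxy alcohol with the C7 oxirane
Conditions: Ti(Oi-Pr)4 (cat.), L-(+)-DIPT, t-BuOOH, 4 Å MS, CH2Cl2, −20 °C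
Reagents that add atoms: tert-butyl hydroperoxide, CC(C)(C)OO
Why: Sharpless asymmetric epoxidation under reagent control, in which L-(+)-tartrate delivers oxygen to the face that turns 2-substituted allyl alcohols into (S)-2-substituted glycidols, which is the C7 configuration of the target, while ketone and ester are inert.

Step 13
Reactants: 19 epoxy alcohol
Product: 20 epoxy aldehyde (C8 = CHO)
Conditions: Dess–Martin periodinane, NaHCO3, CH2Cl2, 0 °C
Reagents that add atoms: none
Why: Dess–Martin oxidation of the primary carbinol gives an aldehyde on a quaternary oxirane carbon, which has no α-hydrogen and cannot epimerise.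

Step 14
Reactants: 21 2-methylbut-3-yn-2-ol
Product: 23 (E)-4-iodo-2-methylbut-3-en-2-ol, via vinylstannane 22 (not isolated)
Conditions: Bu3SnH, PdCl2(PPh3)2 (cat.), THF, 0 °C; then I2, 0 °C
Reagents that add atoms: iodine, II
Why: Palladium-catalysed syn-hydrostannation places tin on the unhindered terminus trans to the carbinol carbon, and iododestannylation with retention gives the E iodide.

Step 15
Reactants: 20 epoxy aldehyde; 23 (E)-4-iodo-2-methylbut-3-en-2-ol
Product: 25 allylic diol (C8–OH as both epimers), via alkenylchromium(III) reagent 24 (not isolated)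
Conditions: CrCl2, NiCl2 (cat.), DMSO, rt
Reagents that add atoms: none
Why: Nozaki–Hiyama–Kishi coupling, in which the alkenylchromium(III) species adds to the aldehyde in preference to the hindered ring ketone and the ester with retention of the E geometry and tolerance of the free tertiary hydroxyl; the C8 configuration is immaterial.

Step 16
Reactants: 25 allylic diol
Product: 26 CNP0292003.1
Conditions: Dess–Martin periodinane, NaHCO3, CH2Cl2, 0 °C
Reagents that add atoms: none
Why: Dess–Martin oxidation of the secondary allylic carbinol gives the C8 enone, while the tertiary C11 hydroxyl cannot be oxidised.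

Compound list
1 | isoprene | CC(=C)C=C | starting material
2 | 2,2,2-trifluoroethyl acrylate | C=CC(=O)OCC(F)(F)F | starting material
3 | 2,2,2-trifluoroethyl (1R)-4-methylcyclohex-3-ene-1-carboxylate | C1C=C(C)CC[C@H]1C(=O)OCC(F)(F)F | intermediate
4 | (1R)-N-methoxy-N,4-dimethylcyclohex-3-ene-1-carboxamide (not isolated) | C1C=C(C)CC[C@H]1C(=O)N(C)OC | intermediate
5 | 1-[(1R)-4-methylcyclohex-3-en-1-yl]ethan-1-one | C1C=C(C)CC[C@H]1C(C)=O | intermediate
6 | potassium 1-[(1R)-4-methylcyclohex-3-en-1-yl]ethen-1-olate (not isolated) | C1C=C(C)CC[C@H]1C(=C)[O-].[K+] | intermediate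
7 | 1-[(1R)-4-methylcyclohex-3-en-1-yl]ethenyl trifluoromethanesulfonate | C1C=C(C)CC[C@H]1C(=C)OS(=O)(=O)C(F)(F)F | intermediate
8 | 1-[(1R)-4-chloro-4-methyl-3-nitrosocyclohexyl]ethenyl trifluoromethanesulfonate (nitrosochloride, diastereomer mixture at the two new centres, present as its dimer; not isolated) | C1C(N=O)C(C)(Cl)CC[C@H]1C(=C)OS(=O)(=O)C(F)(F)F | intermediate
9 | 1-[(1R)-3-(hydroxyimino)-4-methylcyclohex-4-en-1-yl]ethenyl trifluoromethanesulfonate (oxime geometry immaterial) | C1C(=NO)C(C)=CC[C@H]1C(=C)OS(=O)(=O)C(F)(F)F | intermediate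
10 | 1-[(1R)-4-methyl-3-oxocyclohex-4-en-1-yl]ethenyl trifluoromethanesulfonate | C1C(=O)C(C)=CC[C@H]1C(=C)OS(=O)(=O)C(F)(F)F | intermediate
11 | 1-[(1R,3R)-3-hydroxy-4-methylcyclohex-4-en-1-yl]ethenyl trifluoromethanesulfonate (hydroxyl cis to the side chain) | C1[C@@H](O)C(C)=CC[C@H]1C(=C)OS(=O)(=O)C(F)(F)F | intermediate
12 | 1-[(1R,2R,4S,6S)-2-hydroxy-1-methyl-7-oxabicyclo[4.1.0]heptan-4-yl]ethenyl trifluoromethanesulfonate (hydroxyl, oxirane oxygen and side chain all cis) | C1[C@@H](O)[C@@]2(C)O[C@H]2C[C@H]1C(=C)OS(=O)(=O)C(F)(F)F | intermediate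
13 | 1-[(1S,4R,6S)-1-methyl-2-oxo-7-oxabicyclo[4.1.0]heptan-4-yl]ethenyl trifluoromethanesulfonate (oxirane cis to the side chain) | C1C(=O)[C@@]2(C)O[C@H]2C[C@H]1C(=C)OS(=O)(=O)C(F)(F)F | intermediate
14 | sodium (1S,4R,6S)-1-methyl-4-[1-(trifluoromethanesulfonyloxy)ethenyl]-7-oxabicyclo[4.1.0]hept-2-en-2-olate (not isolated) | C1=C([O-])[C@@]2(C)O[C@H]2C[C@H]1C(=C)OS(=O)(=O)C(F)(F)F.[Na+] | intermediate
15 | 1-[(1S,3S,4R,6S)-3-hydroxy-1-methyl-2-oxo-7-oxabicyclo[4.1.0]heptan-4-yl]ethenyl trifluoromethanesulfonate (hydroxyl trans to side chain and oxirane) | O[C@@H]1C(=O)[C@@]2(C)O[C@H]2C[C@H]1C(=C)OS(=O)(=O)C(F)(F)F | intermediate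
16 | isovaleryl chloride (3-methylbutanoyl chloride) | CC(C)CC(Cl)=O | starting material
17 | (1S,3S,4R,6S)-1-methyl-2-oxo-4-[1-(trifluoromethanesulfonyloxy)ethenyl]-7-oxabicyclo[4.1.0]heptan-3-yl 3-methylbutanoate | CC(C)CC(=O)O[C@@H]1C(=O)[C@@]2(C)O[C@H]2C[C@H]1C(=C)OS(=O)(=O)C(F)(F)F | intermediate
18 | (1S,3S,4S,6S)-4-(3-hydroxyprop-1-en-2-yl)-1-methyl-2-oxo-7-oxabicyclo[4.1.0]heptan-3-yl 3-methylbutanoate | CC(C)CC(=O)O[C@@H]1C(=O)[C@@]2(C)O[C@H]2C[C@H]1C(=C)CO | intermediate
19 | (1S,3S,4R,6S)-4-[(2S)-2-(hydroxymethyl)oxiran-2-yl]-1-methyl-2-oxo-7-oxabicyclo[4.1.0]heptan-3-yl 3-methylbutanoate | CC(C)CC(=O)O[C@@H]1C(=O)[C@@]2(C)O[C@H]2C[C@H]1[C@]1(CO)CO1 | intermediate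
20 | (1S,3S,4R,6S)-4-[(2R)-2-formyloxiran-2-yl]-1-methyl-2-oxo-7-oxabicyclo[4.1.0]heptan-3-yl 3-methylbutanoate | CC(C)CC(=O)O[C@@H]1C(=O)[C@@]2(C)O[C@H]2C[C@H]1[C@]1(C=O)CO1 | intermediate
21 | 2-methylbut-3-yn-2-ol | CC(C)(O)C#C | starting material
22 | (E)-2-methyl-4-(tributylstannyl)but-3-en-2-ol (not isolated) | CC(C)(O)/C=C/[Sn](CCCC)(CCCC)CCCC | intermediate
23 | (E)-4-iodo-2-methylbut-3-en-2-ol | CC(C)(O)/C=C/I | intermediate
24 | dichloro[(1E)-3-hydroxy-3-methylbut-1-en-1-yl]chromium(III) (not isolated) | CC(C)(O)/C=C/[Cr](Cl)Cl | intermediate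
25 | (1S,3S,4R,6S)-4-{(2R)-2-[(2E)-1,4-dihydroxy-4-methylpent-2-en-1-yl]oxiran-2-yl}-1-methyl-2-oxo-7-oxabicyclo[4.1.0]heptan-3-yl 3-methylbutanoate (both carbinol epimers) | CC(C)CC(=O)O[C@@H]1C(=O)[C@@]2(C)O[C@H]2C[C@H]1[C@]1(C(O)/C=C/C(C)(C)O)CO1 | intermediate
26 | (1S,3S,4R,6S)-4-{(2R)-2-[(2E)-4-hydroxy-4-methylpent-2-enoyl]oxiran-2-yl}-1-methyl-2-oxo-7-oxabicyclo[4.1.0]heptan-3-yl 3-methylbutanoate (CNP0292003.1) | CC(C)CC(=O)O[C@@H]1C(=O)[C@@]2(C)O[C@H]2C[C@H]1[C@]1(C(=O)/C=C/C(C)(C)O)CO1 | target

Total step count: 16. Longest linear sequence: 15 steps (steps 1–13, 15 and 16); step 14 is a one-step side branch.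

Steps most likely to fail

Step 15. Electron transfer from Cr(II) to the ring α,β-epoxy ketone or the α-acyloxy ketone (reductive C–O cleavage) may compete with the Ni/Cr cycle, and the alkenylchromium may not discriminate fully between the aldehyde and the ring ketone. The fallback sets out from aldehyde 20 and alkyne 21 and returns at diol 25; it uses no reducing metal. Alkyne 21 is silylated (TMSCl, imidazole) to trimethyl[(2-methylbut-3-yn-2-yl)oxy]silane F1. Hydrozirconation with Cp2Zr(H)Cl gives the (E)-alkenylzirconocene chloride F2, which Me2Zn converts at −65 °C into the alkenyl(methyl)zinc F3. This adds to 20 at 0 °C, a carbonyl addition that is selective for aldehydes over ketones and esters, to give the C11 trimethylsilyl ether F4. TBAF buffered with acetic acid then removes the silyl group to give 25.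

Step 9. Deprotonation at the enol triflate (loss of triflate toward the alkyne) may compete with enolisation of the ketone, the sulfonimine by-product may capture the enolate, and facial discrimination at C1 may be incomplete. The fallback sets out from epoxy ketone 13 and returns at allylic alcohol 18; it removes the triflate before any strong base is used. The Stille hydroxymethylation is brought forward to give the allylic alcohol F5, which is protected (TBDPSCl, imidazole) as the silyl ether F6. NaHMDS gives the sodium enolate F7, and oxaziridine oxidation gives the ketol F8. Acylation with 16 gives the isovalerate F9, and HF·pyridine removes the silyl group to give 18. In either variant a minor C1 epimer would be equilibrated with mild base toward the trans ketol.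

Step 4. Nitrosation of the ring alkene may be sluggish or reversible, dehydrochlorination may go toward the methyl group, and the acidic medium may erode the enol triflate. The fallback sets out from triflate 7 and returns at enone 10. Upjohn dihydroxylation (OsO4 cat., NMO) of the electron-rich ring alkene gives the cis-diol F10 as a facial mixture of no consequence. Parikh–Doering oxidation of the secondary hydroxyl gives the α-hydroxy ketone F11. Dehydration of the tertiary carbinol with the Burgess reagent toward C4 gives the conjugated enone 10.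

Further compounds
F1 | step 15 | trimethyl[(2-methylbut-3-yn-2-yl)oxy]silane | CC(C)(O[Si](C)(C)C)C#C
F2 | step 15 | chlorobis(cyclopentadienyl)[(1E)-3-methyl-3-(trimethylsilyloxy)but-1-en-1-yl]zirconium | C[Si](C)(C)OC(C)(C)/C=C/[Zr](Cl)(C1C=CC=C1)C1C=CC=C1
F3 | step 15 | methyl[(1E)-3-methyl-3-(trimethylsilyloxy)but-1-en-1-yl]zinc | C[Zn]/C=C/C(C)(C)O[Si](C)(C)C
F4 | step 15 | C11 trimethylsilyl ether of diol 25 (both C8 epimers) | CC(C)CC(=O)O[C@@H]1C(=O)[C@@]2(C)O[C@H]2C[C@H]1[C@]1(C(O)/C=C/C(C)(C)O[Si](C)(C)C)CO1
F5 | step 9 | (1S,4R,6S)-4-(3-hydroxyprop-1-en-2-yl)-1-methyl-7-oxabicyclo[4.1.0]heptan-2-one | C1C(=O)[C@@]2(C)O[C@H]2C[C@H]1C(=C)CO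
F6 | step 9 | tert-butyldiphenylsilyl ether of F5 | C1C(=O)[C@@]2(C)O[C@H]2C[C@H]1C(=C)CO[Si](c1ccccc1)(c1ccccc1)C(C)(C)C
F7 | step 9 | sodium enolate of F6 (C1=C2 enolate) | C1=C([O-])[C@@]2(C)O[C@H]2C[C@H]1C(=C)CO[Si](c1ccccc1)(c1ccccc1)C(C)(C)C.[Na+]
F8 | step 9 | C1 ketol of F6 (hydroxyl trans to the side chain) | O[C@@H]1C(=O)[C@@]2(C)O[C@H]2C[C@H]1C(=C)CO[Si](c1ccccc1)(c1ccccc1)C(C)(C)C
F9 | step 9 | C1 isovalerate of F8 | CC(C)CC(=O)O[C@@H]1C(=O)[C@@]2(C)O[C@H]2C[C@H]1C(=C)CO[Si](c1ccccc1)(c1ccccc1)C(C)(C)C
F10 | step 4 | 1-[(1R)-3,4-dihydroxy-4-methylcyclohexyl]ethenyl trifluoromethanesulfonate (cis-diol, facial mixture) | C1C(O)C(C)(O)CC[C@H]1C(=C)OS(=O)(=O)C(F)(F)F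
F11 | step 4 | 1-[(1R)-4-hydroxy-4-methyl-3-oxocyclohexyl]ethenyl trifluoromethanesulfonate (mixture at the carbinol carbon) | C1C(=O)C(C)(O)CC[C@H]1C(=C)OS(=O)(=O)C(F)(F)F
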